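The lactone ring is cut at C3–C4 (carbinol carbon to benzylic methylene) and, with it, at O2–C1. The exploited feature is C4 itself: it sits between the benzene ring (ring A) and, through C4a–C8a, the C1 carbonyl. A temporary carboxyl on C4, tied back to C1 as 6,8-dimethoxyhomophthalic anhydride, makes C4 an enolisable nucleophile and C1 an internal acyl donor. One catalytic asymmetric formal [4+2] annulation with 8-oxododecanal then forms C4–C3, fixes C3 as R and closes the lactone ring. The precursor is thus a bicyclic anhydride plus an open-chain keto aldehyde; radical decarboxylation at C4 and chelation-directed O-demethylation at C8 complete the route.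

Key step: step 5

Assumption: the quinidine-derived squaramide is taken to deliver the 3R series with this aliphatic aldehyde; if the sense of induction is the opposite, the quinine-derived pseudoenantiomer takes its place and nothing else changes.

Step 1
Reactants: 1 2,4-dimethoxy-6-methylbenzoic acid
Product: 3 2-(carboxymethyl)-4,6-dimethoxybenzoic acid, via benzylic dianion 2 (not isolated)
Conditions: LiN(i-Pr)2 (2.3 equiv), THF, −78 → 0 °C; cannulate onto solid CO2/THF, −78 °C; aq. HCl
Reagents that add atoms: carbon dioxide, O=C=O
Why: Lateral (benzylic) lithiation of the lithium carboxylate gives the ortho-toluate dianion, whose benzylic carbon is carboxylated by CO2, inverse addition limiting proton transfer from the product.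

Step 2
Reactants: 3 2-(carboxymethyl)-4,6-dimethoxybenzoic acid
Product: 4 6,8-dimethoxyisochromane-1,3-dione (6,8-dimethoxyhomophthalic anhydride)
Conditions: Ac2O (1.5 equiv), PhMe, 110 °C
Reagents that add atoms: none
Why: Cyclodehydration of the 1,5-diacid through a mixed anhydride and intramolecular acyl substitution should give the six-membered cyclic anhydride.

Step 3
Reactants: 5 non-8-enoic acid; 6 n-butyllithium
Product: 8 tridec-12-en-5-one, via gem-diolate 7 (not isolated)
Conditions: n-BuLi (2.1 equiv), Et2O, 0 °C → rt; pour into cold aq. HCl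
Reagents that add atoms: none
Why: Organolithium ketone synthesis from a carboxylic acid: the first equivalent forms the lithium carboxylate and the second adds to give a dilithium gem-diolate that releases the ketone only on acidic quench, so over-addition should be avoided.

Step 4
Reactants: 8 tridec-12-en-5-one
Product: 10 8-oxododecanal, via ozonide 9 (not isolated)
Conditions: O3, CH2Cl2, −78 °C; then PPh3, −78 °C → rt
Reagents that add atoms: ozone, [O-][O+]=O
Why: Ozonolysis (Criegee mechanism) of the only C=C bond with reductive work-up should give the aldehyde, the dialkyl ketone being inert.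

Step 5
Reactants: 4 6,8-dimethoxyisochromane-1,3-dione; 10 8-oxododecanal
Product: 12 (3R,4S)-6,8-dimethoxy-1-oxo-3-(7-oxoundecyl)isochromane-4-carboxylic acid, via aldol adduct 11 (not isolated)
Conditions: 3-[3,5-bis(trifluoromethyl)anilino]-4-[(9-deoxy-epi-quinidin-9-yl)amino]cyclobut-3-ene-1,2-dione (quinidine-derived squaramide, 10 mol %), t-BuOMe, −15 °C → rt; aq. HCl wash
Reagents that add atoms: none
Why: The quinuclidine nitrogen of the catalyst enolises anhydride 4 at C4 while the squaramide N–H pair binds the aldehyde carbonyl; the C4 enolate adds to the aldehyde carbon (new C4–C3 bond, adduct 11) and the C3 alkoxide at once acylates the aryl-bound C1 carbonyl, so the anhydride ring opens as the lactone ring closes and the other anhydride carbonyl is left as the C4 carboxylic acid. The closest known reaction type is the cinchona-squaramide-catalysed asymmetric formal [4+2] cycloaddition (aldol–lactonisation) of homophthalic anhydrides with aldehydes. The one ring formed, the lactone ring (C1, O2, C3, C4, C4a, C8a), is assembled by C4–C3 bond formation followed directly by 6-exo-trig acyl substitution of O2 on C1; attack on the other anhydride carbonyl would need a four-membered ring, so the regiochemistry is fixed. C3 is set by the catalyst, which should present one enantiotopic face of the hydrogen-bonded aldehyde to the ion-paired enolate; C4 is expected trans to the C3 chain, is epimerisable and is erased in step 6, so only the sense at C3 matters. The step needs chemoselectivity for the aldehyde over the ketone of 10 and for cross-aldol over anhydride self-condensation; the far lower electrophilicity of the dialkyl ketone and slow addition of 4 at low temperature should secure both.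

Step 6
Reactants: 12 (3R,4S)-6,8-dimethoxy-1-oxo-3-(7-oxoundecyl)isochromane-4-carboxylic acid
Product: 13 (3R)-6,8-dimethoxy-3-(7-oxoundecyl)isochroman-1-one
Conditions: 9-mesityl-10-phenylacridinium tetrafluoroborate (5 mol %), PhSSPh (10 mol %), i-Pr2NEt (20 mol %), CF3CH2OH, 450 nm LEDs, rt
Reagents that add atoms: none
Why: Photoredox hydrodecarboxylation of an arylacetic acid (carboxylate oxidation, loss of CO2 to the C4 benzylic radical, hydrogen-atom transfer from thiophenol) should remove the activating carboxyl without touching C3, and both C4 epimers of 12 converge on 13.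

Step 7
Reactants: 13 (3R)-6,8-dimethoxy-3-(7-oxoundecyl)isochroman-1-one
Product: 15 (3R)-8-hydroxy-6-methoxy-3-(7-oxoundecyl)isochroman-1-one, via aryloxydichloroborane 14 (not isolated)
Conditions: BCl3 (2.5 equiv), CH2Cl2, −78 → 0 °C; then H2O
Reagents that add atoms: none
Why: Chelation-controlled Lewis-acid ether cleavage: boron bound to the C1 carbonyl should cleave only the peri C8 methyl ether, leaving the C6 methoxy, lactone, ketone and C3 stereocentre untouched.

Compound list
1 | 2,4-dimethoxy-6-methylbenzoic acid | Cc1cc(OC)cc(OC)c1C(=O)O | starting material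
2 | lithium 2-(lithiomethyl)-4,6-dimethoxybenzoate (benzylic dianion) | [Li+].[Li+].[CH2-]c1cc(OC)cc(OC)c1C(=O)[O-] | intermediate
3 | 2-(carboxymethyl)-4,6-dimethoxybenzoic acid | OC(=O)Cc1cc(OC)cc(OC)c1C(=O)O | intermediate
4 | 6,8-dimethoxyisochromane-1,3-dione | O=C1Cc2cc(OC)cc(OC)c2C(=O)O1 | intermediate
5 | non-8-enoic acid | C=CCCCCCCC(=O)O | starting material
6 | n-butyllithium | [Li]CCCC | starting material
7 | dilithium tridec-12-ene-5,5-bis(olate) (gem-diolate) | [Li+].[Li+].CCCCC([O-])([O-])CCCCCCC=C | intermediate
8 | tridec-12-en-5-one | CCCCC(=O)CCCCCCC=C | intermediate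
9 | 3-(7-oxoundecyl)-1,2,4-trioxolane (ozonide) | CCCCC(=O)CCCCCCC1OCOO1 | intermediate
10 | 8-oxododecanal | CCCCC(=O)CCCCCCC=O | intermediate
11 | (4S)-4-[(1R)-1-hydroxy-8-oxododecyl]-6,8-dimethoxyisochromane-1,3-dione (aldol adduct) | CCCCC(=O)CCCCCC[C@@H](O)[C@H]1C(=O)OC(=O)c2c(OC)cc(OC)cc12 | intermediate
12 | (3R,4S)-6,8-dimethoxy-1-oxo-3-(7-oxoundecyl)isochromane-4-carboxylic acid | CCCCC(=O)CCCCCC[C@@H]1[C@@H](C(O)=O)c2cc(OC)cc(OC)c2C(=O)O1 | intermediate
13 | (3R)-6,8-dimethoxy-3-(7-oxoundecyl)isochroman-1-one | CCCCC(=O)CCCCCC[C@@H]1Cc2cc(OC)cc(OC)c2C(=O)O1 | intermediate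
14 | (3R)-8-(dichloroboranyloxy)-6-methoxy-3-(7-oxoundecyl)isochroman-1-one | CCCCC(=O)CCCCCC[C@@H]1Cc2cc(OC)cc(OB(Cl)Cl)c2C(=O)O1 | intermediate
15 | (3R)-8-hydroxy-6-methoxy-3-(7-oxoundecyl)isochroman-1-one | CCCCC(=O)CCCCCC[C@@H]1Cc2cc(OC)cc(O)c2C(=O)O1 | target

Total step count: 7
Longest linear sequence: 5 steps (steps 3, 4, 5, 6, 7; equally steps 1, 2, 5, 6, 7)

Steps most likely to fail

Step 5. The catalyst may discriminate the faces of the unbranched aliphatic aldehyde only weakly, which would leave C3 in low enantiomeric purity. The fallback sets out from 4 and 10 and comes back at 12. The annulation would be run with an achiral base (i-Pr2NEt, CH2Cl2, 0 °C) and should give racemic trans-6,8-dimethoxy-1-oxo-3-(7-oxoundecyl)isochromane-4-carboxylic acid F1 in place of the single enantiomer. Classical resolution of F1 with 1-phenylethylamine (the enantiomer giving the less soluble salt with the 3R,4S acid) in EtOAc/EtOH should let 1-phenylethylammonium (3R,4S)-6,8-dimethoxy-1-oxo-3-(7-oxoundecyl)isochromane-4-carboxylate F2 crystallise, while the diastereomeric salt 1-phenylethylammonium (3S,4R)-6,8-dimethoxy-1-oxo-3-(7-oxoundecyl)isochromane-4-carboxylate F3 should stay in the mother liquor. Aqueous HCl then returns F2 to 12.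

Step 6. The excited acridinium may oxidise the electron-rich dimethoxyarene, or the base may open the lactone by elimination across C3–C4, in competition with decarboxylation. The fallback sets out from 12 and comes back at 13 by a Barton reductive decarboxylation. DCC, 2-mercaptopyridine N-oxide and catalytic DMAP in CH2Cl2 in the dark should give 2-thioxopyridin-1(2H)-yl (3R,4S)-6,8-dimethoxy-1-oxo-3-(7-oxoundecyl)isochromane-4-carboxylate F4 as the Barton ester. Irradiation of F4 with visible light in toluene with t-BuSH should then give 13 by a radical chain in which the C4 radical takes hydrogen from the thiol.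

Step 1. Proton transfer from the freshly formed arylacetate to unreacted dianion, and carboxylation of the amide base, may return starting acid. The fallback sets out from 1 and comes back at 3. MeI and K2CO3 in DMF should give methyl 2,4-dimethoxy-6-methylbenzoate F5 from 1. Lateral lithiation of F5 with LiN(i-Pr)2 (2.2 equiv, THF, −78 °C) and C-acylation with dimethyl carbonate should give methyl 2-(2-methoxy-2-oxoethyl)-4,6-dimethoxybenzoate F6 which is held as its enolate until the quench. KOH in aqueous EtOH at reflux, then HCl, should convert F6 into 3.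

Further compounds
F1 | step 5 | racemic trans-6,8-dimethoxy-1-oxo-3-(7-oxoundecyl)isochromane-4-carboxylic acid | CCCCC(=O)CCCCCCC1C(C(O)=O)c2cc(OC)cc(OC)c2C(=O)O1
F2 | step 5 | 1-phenylethylammonium (3R,4S)-6,8-dimethoxy-1-oxo-3-(7-oxoundecyl)isochromane-4-carboxylate (the cation, a single enantiomer, is drawn without its configuration here and in F3) | CC([NH3+])c1ccccc1.CCCCC(=O)CCCCCC[C@@H]1[C@@H](C([O-])=O)c2cc(OC)cc(OC)c2C(=O)O1
F3 | step 5 | 1-phenylethylammonium (3S,4R)-6,8-dimethoxy-1-oxo-3-(7-oxoundecyl)isochromane-4-carboxylate | CC([NH3+])c1ccccc1.CCCCC(=O)CCCCCC[C@H]1[C@H](C([O-])=O)c2cc(OC)cc(OC)c2C(=O)O1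
F4 | step 6 | 2-thioxopyridin-1(2H)-yl (3R,4S)-6,8-dimethoxy-1-oxo-3-(7-oxoundecyl)isochromane-4-carboxylate | CCCCC(=O)CCCCCC[C@@H]1[C@@H](C(=O)On3ccccc3=S)c2cc(OC)cc(OC)c2C(=O)O1
F5 | step 1 | methyl 2,4-dimethoxy-6-methylbenzoate | Cc1cc(OC)cc(OC)c1C(=O)OC
F6 | step 1 | methyl 2-(2-methoxy-2-oxoethyl)-4,6-dimethoxybenzoate | COC(=O)Cc1cc(OC)cc(OC)c1C(=O)OC
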